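## The problem

The target (21) is a biflavanone in which C3 of an eriodictyol-type chroman-4-one (upper unit) is bonded to C8'' of a naringenin-type chroman-4-one (lower unit). This sp3–sp2 junction is crowded: on the upper side it lies between the C4 carbonyl and the C2 aryl group, on the lower side between the oxygen-bearing carbons C7'' and C8a'', and the lower unit must be joined through C8'' and not C6''. There are three stereocentres, upper C2 (R) and C3 (S), trans to each other, and lower C2'' (R). C3 is α to a ketone and epimerisable, so C2 controls C3 through the preference for the diequatorial trans isomer, whereas C2'' is too remote to control the upper pair or to be controlled by it and needs a reagent-controlled step of its own. Both flavanone rings open by retro-oxa-Michael reaction under base, which would erase C2 or C2'', and the free polyphenol is sensitive to acid and to oxidation, so it has to be unveiled last under neutral conditions. The enabling feature is that upper C2 is an O1-bound benzylic methine attached to C3, which is α to C4=O and carries C8''. This is the array formed when a metal carbene at C3 inserts into a benzylic C–H bond of an aryl benzyl ether ortho to the ring A ketone.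

## Retrosynthesis

**End game (21 ⇒ 20 ⇒ 19 ⇒ 18 ⇒ 17).** The last step cuts all benzyl-type C–O bonds of 20 by neutral hydrogenolysis, which leaves both base-sensitive rings alone. Before that, the lower phenols are silyl ethers (19) and the lower carbonyl C4'' is a silyl-protected carbinol (17, via 18). A lower ketone would be enolised, arylated or ring-opened by the alkoxide base needed for the C8''–CH2 bond, and O7'' needs a group without α-hydrogen because it sits ortho to the future carbene. Building the lower flavanone after ring C instead would need hydroxide-mediated aldol chemistry on a molecule that already holds the upper flavanone. The mask costs two redox steps but removes every basic step from that stage.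

**Upper ring C (17 ⇒ 15).** Cutting C2–C3 gives the α-aryl-α-diazoketone 15. C3 is the diazo carbon and C2 is the benzylic CH2 of a 3,4-bis(benzyloxy)benzyl ether on the ortho oxygen of ring A. The neighbouring cuts are weaker. An O1–C2 cut (oxa-Michael closure of an α-aryl chalcone) needs a doubly hindered tetrasubstituted enone and gives no handle on absolute configuration. A C3–C8'' cut (arylation of a flavanone at C3) needs a base that opens the ring. The insertion cut removes one ring and both upper stereocentres, keeps C4 as a ketone and turns C2 into a protecting-group carbon. The forward step must prefer 1,6-insertion over attack on the ether oxygen and pick one benzylic hydrogen under catalyst control. C3 then settles trans (through epimer 16). Both ortho ethers of 15 are identical, so either insertion gives 17, and the unused one stays as the O5 protecting group.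

**Diazoketone and deoxybenzoin (15 ⇒ 14 ⇒ 13 + 9).** The diazo group comes from diazo transfer to the activated methylene of deoxybenzoin 14. Cutting 14 at CH2–C8'' gives the enolate of acetophenone 13 and aryl bromide 9. The alternative C(=O)–aryl cut (Friedel–Crafts acylation of a phloroglucinol triether) needs acid that would strip the electron-rich benzyl ethers. The chosen cut splits the molecule into two fragments of similar size, both derived from 1. The coupling must accept a bromide flanked by the ring oxygen and a silyloxy group, which is why 9 has no carbonyl group and no acidic centre.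

**Upper fragment (13 ⇒ 12 ⇒ 11 ⇒ 1 + 10).** Three aryl ether C–O bonds are cut, one per step, all to the same electrophile 10. Using one electrophile avoids any protecting-group exchange and makes the two ortho ethers equivalent. The three hydroxyls of 1 differ in acidity: the para one is free, the first ortho one is only loosely held, and the last is locked in the hydrogen bond to the acetyl group. They are therefore taken in that order under bases of rising strength (via 11 and 12). Forcing all three at once on the free triphenol with this electron-rich benzylic chloride would invite C-benzylation of the phloroglucinol ring, whereas each staged alkylation needs only to favour oxygen over carbon on a partly etherified, less nucleophilic ring.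

**Masked lower unit (9 ⇒ 8 ⇒ 7).** No skeletal bond is cut. The C4'' ketone of flavanone 7 is reduced and silylated. Besides protecting the ketone, this makes the O7'' silyl ether an ordinary aryl silyl ether instead of a base-labile vinylogous silyl ester.

**Lower stereocentre (7 ⇒ 5 + 6).** The C2''–aryl bond is cut to chromone 5 and arylboronic acid 6. An O1''–C2'' cut (oxa-Michael closure of a 2'-hydroxychalcone) is reversible, gives only moderate enantioselectivity and needs hydroxide, which the silyl ethers would not survive. The forward step is an enantioselective conjugate arylation under base-free conditions that tolerates the aryl bromide.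

**Bromochromone (5 ⇒ 3 ⇒ 2 ⇒ 1).** O1''–C2'' and the C2''–C3'' one-carbon unit are cut to give bromoacetophenone 3. Bromine is placed on 2 next to the only free phenol, and since only that phenol can cyclise, bromine ends up at C8'' rather than C6''. 2 comes from 1 by silylating the two hydroxyls not held in the hydrogen bond to the acetyl group.

## Roads not taken

Alternative 1: Lower ring A is grown on C3 by cutting C8''–C8a'' and C6''–C7''. The flavan-3-yl siloxyalkyne A2 is heated with 3-(benzyloxy)cyclobut-2-en-1-one A3. Ring opening to a vinylketene, [2+2] addition to the ynol ether, 4π opening, 6π closure and tautomerisation give the resorcinol A1.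
- Merits: the C3–C8'' bond starts as an unhindered sp3–sp bond, so no coupling at a doubly ortho-substituted arene is needed. Ring A emerges with three differentiated oxygens, which settles the 8- versus 6-linkage. The upper unit is a flavan and tolerates the basic steps of a later chalcone synthesis. In these respects it is better than the chosen plan.
- Weak points: A1 has CH2 at C4, so a late benzylic oxidation is needed next to the C2 benzylic ether and several electron-rich rings. The trans C2/C3 relation must already be present in A2, and with C4 as CH2 a wrong C3 configuration cannot be corrected by epimerisation. The whole lower ring C and C2'' remain to be built.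
- Comparison: the chosen plan keeps C4 as a ketone throughout (so C3 is self-correcting) and brings the lower unit in complete. It pays with a hindered palladium coupling.

Alternative 2: Ring C is cut at C3–C4 and O1–C2. A chiral phosphoric acid dehydrates 2-(hydroxymethyl)-3,5-bis(benzyloxy)phenol A5 to an o-quinone methide, which adds to the (E)-stilbene A6 in an oxa-[4+2] reaction to give chroman A4.
- Merits: two bonds and both stereocentres form in one convergent step. The trans relation follows stereospecifically from the alkene geometry instead of from equilibration. The electron-rich dialkoxyphenyl end against the pivaloylated end fixes the regiochemistry. It is more convergent for ring C than the chosen plan.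
- Weak points: the dienophile is an unactivated 1,2-diarylalkene with a doubly ortho-substituted aryl group and no hydrogen-bond handle for the catalyst. A4 again needs C4 oxidation. After pivalate removal the lower ring is a symmetric triol, so the 6/8 question and all lower-unit chemistry remain.
- Comparison: the chosen plan forms one bond less in its key step, but its product is four functional-group steps from the target.

Alternative 3: Ring C is cut at O1–C8a and C4–C4a. Fluoride releases an aryne from silyl triflate A9. The alkoxide of the anti-aldol ester A8 adds to it, and the resulting aryl anion attacks the ester to give chromanone A7.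
- Merits: C4 arrives as a ketone. Both stereocentres come from an aldol reaction, whose absolute control is more predictable than a catalyst-controlled C–H insertion on a chiral substrate. The 3-alkoxy group steers the aryne regiochemistry.
- Weak points: the β-alkoxide of an α,β-diaryl-β-hydroxy ester can undergo retro-aldol cleavage under fluoride, which would erode both centres. The anti-aldol of a doubly ortho-substituted arylacetate is itself demanding. Removal of the methoxymethyl ethers needs acid next to the C4 ketone. The lower flavanone would have to be built on a base-sensitive product.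
- Comparison: the chosen plan has no alkoxide intermediate, a self-correcting C3 and the lower unit already in place.

Key step: step 12

Remarks:
- The C4'' centre made in step 5 (drawn 4R, 2,4-cis) is a temporary mask. Either epimer would serve, and it is removed in step 14.
- Compound 10 is taken as a purchasable reagent.
- The ligand antipode in step 4 is the one expected to give 2R by analogy with cyclic enones. If the product proves to be 2S, the other antipode is used.

## Route

Step 1
Reactants: 1 2',4',6'-trihydroxyacetophenone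
Product: 2 1-[2-hydroxy-4,6-bis(triisopropylsilyloxy)phenyl]ethanone
Conditions: i-Pr3SiCl (2.3 equiv), imidazole, DMAP (cat.), DMF, 0 → 40 °C
Reagents that add atoms: chlorotriisopropylsilane, CC(C)[Si](Cl)(C(C)C)C(C)C
Why: Phenol silylation; the third hydroxyl is held in the hydrogen bond to the acetyl carbonyl and should resist the bulky chlorosilane, as in the usual twofold protection of phloroacetophenone.

Step 2
Reactants: 2 1-[2-hydroxy-4,6-bis(triisopropylsilyloxy)phenyl]ethanone
Product: 3 1-[3-bromo-2-hydroxy-4,6-bis(triisopropylsilyloxy)phenyl]ethanone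
Conditions: NBS (1.0 equiv), CH2Cl2, −20 → 0 °C
Reagents that add atoms: N-bromosuccinimide, O=C1CCC(=O)N1Br
Why: Electrophilic aromatic bromination ortho to the free chelated phenol; the other open position lies between two triisopropylsilyloxy groups and is shielded, so bromine should enter next to the oxygen that becomes O1''.

Step 3
Reactants: 3 1-[3-bromo-2-hydroxy-4,6-bis(triisopropylsilyloxy)phenyl]ethanone
Product: 5 8-bromo-5,7-bis(triisopropylsilyloxy)-4H-chromen-4-one, via enaminone 4 (not isolated)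
Conditions: Me2NCH(OMe)2, toluene, 90 °C; then HCl (2 M aq), CH2Cl2, rt
Reagents that add atoms: N,N-dimethylformamide dimethyl acetal, COC(OC)N(C)C
Why: Enaminone route to chromones: condensation at the methyl ketone, then acid-induced conjugate addition of the phenol and loss of dimethylamine; only the free ortho oxygen can cyclise, which fixes bromine at C8''.

Step 4
Reactants: 5 8-bromo-5,7-bis(triisopropylsilyloxy)-4H-chromen-4-one; 6 4-(benzyloxy)phenylboronic acid
Product: 7 (2R)-2-[4-(benzyloxy)phenyl]-8-bromo-5,7-bis(triisopropylsilyloxy)chroman-4-one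
Conditions: Pd(OCOCF3)2 (5 mol%), (S)-4-tert-butyl-2-(pyridin-2-yl)-4,5-dihydrooxazole (6 mol%), NH4PF6 (30 mol%), H2O (5 equiv), ClCH2CH2Cl, 60 °C
Reagents that add atoms: none
Why: Enantioselective conjugate addition of an arylboronic acid to a chromone with a cationic divalent palladium pyridine-oxazoline catalyst; the tert-butyl group of the ligand shields one face of the bound enone so that aryl migration sets C2'' (2R intended), and the base-free medium should spare the aryl bromide, the silyl ethers and the new stereocentre.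

Step 5
Reactants: 7 (2R)-2-[4-(benzyloxy)phenyl]-8-bromo-5,7-bis(triisopropylsilyloxy)chroman-4-one
Product: 8 (2R,4R)-2-[4-(benzyloxy)phenyl]-8-bromo-5,7-bis(triisopropylsilyloxy)chroman-4-ol
Conditions: NaBH4, CeCl3·7H2O, MeOH–THF, −20 → 0 °C
Reagents that add atoms: none
Why: Luche-type hydride reduction; axial delivery of hydride to the half-chair with equatorial C2'' aryl should give the 2,4-cis alcohol (substrate control), a centre that serves only as a mask.

Step 6
Reactants: 8 (2R,4R)-2-[4-(benzyloxy)phenyl]-8-bromo-5,7-bis(triisopropylsilyloxy)chroman-4-ol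
Product: 9 (2R,4R)-2-[4-(benzyloxy)phenyl]-8-bromo-4-(triethylsilyloxy)-5,7-bis(triisopropylsilyloxy)chroman
Conditions: Et3SiOTf, 2,6-lutidine, CH2Cl2, −78 → 0 °C
Reagents that add atoms: triethylsilyl trifluoromethanesulfonate, CC[Si](CC)(CC)OS(=O)(=O)C(F)(F)F
Why: Silylation of a hindered secondary benzylic alcohol with a silyl triflate and a hindered base; the alkyl triethylsilyl ether can later be removed by acidic fluoride without loss of the aryl triisopropylsilyl ethers.

Step 7
Reactants: 1 2',4',6'-trihydroxyacetophenone; 10 3,4-bis(benzyloxy)benzyl chloride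
Product: 11 1-(4-{[3,4-bis(benzyloxy)benzyl]oxy}-2,6-dihydroxyphenyl)ethanone
Conditions: 10 (1.0 equiv), CsHCO3 (1.5 equiv), KI (cat.), MeCN, 60 °C
Reagents that add atoms: none
Why: Regioselective Williamson etherification; the para hydroxyl is the most acidic and the only one free of the hydrogen bond to the acetyl group, so a hydrogencarbonate base ionises it alone. Any over-alkylated material is the bis-ether 12 of the next step.

Step 8
Reactants: 11 1-(4-{[3,4-bis(benzyloxy)benzyl]oxy}-2,6-dihydroxyphenyl)ethanone; 10 3,4-bis(benzyloxy)benzyl chloride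
Product: 12 1-(2,4-bis{[3,4-bis(benzyloxy)benzyl]oxy}-6-hydroxyphenyl)ethanone
Conditions: 10 (1.05 equiv), K2CO3 (1.5 equiv), KI (cat.), acetone, reflux
Reagents that add atoms: none
Why: Williamson etherification of one of the two equivalent ortho hydroxyls; the remaining one is then locked in the hydrogen bond to the acetyl carbonyl and is inert to K2CO3 in acetone, which stops the reaction at the mono-ortho stage.

Step 9
Reactants: 12 1-(2,4-bis{[3,4-bis(benzyloxy)benzyl]oxy}-6-hydroxyphenyl)ethanone; 10 3,4-bis(benzyloxy)benzyl chloride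
Product: 13 1-(2,4,6-tris{[3,4-bis(benzyloxy)benzyl]oxy}phenyl)ethanone
Conditions: 10 (1.3 equiv), Cs2CO3 (2 equiv), n-Bu4NI (cat.), DMF, 60 °C
Reagents that add atoms: none
Why: Williamson etherification of the chelated phenol, which needs the stronger, more soluble caesium base in DMF and iodide catalysis. The para ether is a spectator and the two identical ortho ethers are the C–H donors for step 12.

Step 10
Reactants: 13 1-(2,4,6-tris{[3,4-bis(benzyloxy)benzyl]oxy}phenyl)ethanone; 9 (2R,4R)-2-[4-(benzyloxy)phenyl]-8-bromo-4-(triethylsilyloxy)-5,7-bis(triisopropylsilyloxy)chroman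
Product: 14 2-{(2R,4R)-2-[4-(benzyloxy)phenyl]-4-(triethylsilyloxy)-5,7-bis(triisopropylsilyloxy)chroman-8-yl}-1-(2,4,6-tris{[3,4-bis(benzyloxy)benzyl]oxy}phenyl)ethanone
Conditions: Pd(OAc)2 (5 mol%), XPhos [2-dicyclohexylphosphino-2',4',6'-triisopropylbiphenyl] (10 mol%), NaOt-Bu (2.5 equiv), 13 (1.5 equiv), toluene, 80 °C
Reagents that add atoms: none
Why: Palladium-catalysed α-arylation of a methyl ketone enolate with an aryl bromide (Buchwald–Hartwig type); the bulky biarylphosphine supports oxidative addition to the doubly ortho-substituted bromide and reductive elimination, the size of both partners should prevent diarylation, and 9 offers no carbonyl or acidic centre to the base.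

Step 11
Reactants: 14 2-{(2R,4R)-2-[4-(benzyloxy)phenyl]-4-(triethylsilyloxy)-5,7-bis(triisopropylsilyloxy)chroman-8-yl}-1-(2,4,6-tris{[3,4-bis(benzyloxy)benzyl]oxy}phenyl)ethanone
Product: 15 2-diazo-2-{(2R,4R)-2-[4-(benzyloxy)phenyl]-4-(triethylsilyloxy)-5,7-bis(triisopropylsilyloxy)chroman-8-yl}-1-(2,4,6-tris{[3,4-bis(benzyloxy)benzyl]oxy}phenyl)ethanone
Conditions: 4-acetamidobenzenesulfonyl azide (1.5 equiv), DBU (2 equiv), MeCN–THF, 0 °C → rt
Reagents that add atoms: 4-acetamidobenzenesulfonyl azide, CC(=O)Nc1ccc(cc1)S(=O)(=O)N=[N+]=[N-]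
Why: Regitz diazo transfer to the benzylic methylene of a deoxybenzoin, the only acidic site in the molecule; silyl and benzyl ethers are inert to DBU.

Step 12
Reactants: 15 2-diazo-2-{(2R,4R)-2-[4-(benzyloxy)phenyl]-4-(triethylsilyloxy)-5,7-bis(triisopropylsilyloxy)chroman-8-yl}-1-(2,4,6-tris{[3,4-bis(benzyloxy)benzyl]oxy}phenyl)ethanone
Product: 17 (2R,3S)-2-[3,4-bis(benzyloxy)phenyl]-5,7-bis{[3,4-bis(benzyloxy)benzyl]oxy}-3-{(2R,4R)-2-[4-(benzyloxy)phenyl]-4-(triethylsilyloxy)-5,7-bis(triisopropylsilyloxy)chroman-8-yl}chroman-4-one, via cis C3 epimer 16 (not isolated)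
Conditions: Rh2(S-PTTL)4 {dirhodium tetrakis[N-phthaloyl-(S)-tert-leucinate]} (2 mol%), CH2Cl2, slow addition of 15, 0 → 40 °C; then DBU (0.2 equiv), 0 °C, AcOH quench
Reagents that add atoms: none
Why: The dirhodium carboxylate takes up the diazo carbon with loss of N2 to give an electrophilic carbene at C3, which inserts through a three-centre, hydride-transfer-like transition state into a benzylic C–H bond of an ortho 3,4-bis(benzyloxy)benzyl ether. The closest known reaction type is the chiral dirhodium carboxylate-catalysed intramolecular C–H insertion of 2-alkoxyaryl α-diazoketones to chroman-4-ones, together with enantioselective benzylic ether insertions of aryl-substituted carbenes. Ring C closes as a six-membered ring by 1,6-insertion, forming C2–C3. C2 is set by the catalyst, which selects one of the two benzylic hydrogens and replaces it with retention; the antipodal catalyst is used if the chiral lower unit proves mismatched. C3 is expected to form mainly cis (16) and is then equilibrated through the enol to the diequatorial trans isomer, so C2 controls C3. Insertion must win over attack of the ether oxygen on the carbene (oxonium ylide, then [1,2]-shift); the C–H bond is doubly activated by the ether oxygen and the electron-rich dialkoxyaryl ring, and the bulky phthalimido carboxylates and a non-coordinating solvent disfavour the ylide. Site selectivity is secured because both ortho ethers are identical and the para ether is out of reach. On the lower aryl group the ortho positions carry a silyl ether and the ring oxygen, whose C2''–H could only react by forming a bridged ring, so no five-membered insertion competes.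

Step 13
Reactants: 17 (2R,3S)-2-[3,4-bis(benzyloxy)phenyl]-5,7-bis{[3,4-bis(benzyloxy)benzyl]oxy}-3-{(2R,4R)-2-[4-(benzyloxy)phenyl]-4-(triethylsilyloxy)-5,7-bis(triisopropylsilyloxy)chroman-8-yl}chroman-4-one
Product: 18 (2R,3S)-2-[3,4-bis(benzyloxy)phenyl]-5,7-bis{[3,4-bis(benzyloxy)benzyl]oxy}-3-{(2R,4R)-2-[4-(benzyloxy)phenyl]-4-hydroxy-5,7-bis(triisopropylsilyloxy)chroman-8-yl}chroman-4-one
Conditions: HF·pyridine, pyridine, THF, 0 °C → rt
Reagents that add atoms: none
Why: Acidic fluoride cleaves an alkyl triethylsilyl ether much faster than aryl triisopropylsilyl ethers; excess pyridine keeps the benzylic alcohol and the dialkoxybenzyl ethers from ionising.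

Step 14
Reactants: 18 (2R,3S)-2-[3,4-bis(benzyloxy)phenyl]-5,7-bis{[3,4-bis(benzyloxy)benzyl]oxy}-3-{(2R,4R)-2-[4-(benzyloxy)phenyl]-4-hydroxy-5,7-bis(triisopropylsilyloxy)chroman-8-yl}chroman-4-one
Product: 19 (2R,3S)-2-[3,4-bis(benzyloxy)phenyl]-5,7-bis{[3,4-bis(benzyloxy)benzyl]oxy}-3-{(2R)-2-[4-(benzyloxy)phenyl]-4-oxo-5,7-bis(triisopropylsilyloxy)chroman-8-yl}chroman-4-one
Conditions: Dess–Martin periodinane, NaHCO3, CH2Cl2, 0 °C → rt
Reagents that add atoms: none
Why: Dess–Martin oxidation of a secondary benzylic alcohol under buffered, non-basic conditions restores the lower flavanone; C2'' is not α to the new ketone and is untouched.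

Step 15
Reactants: 19 (2R,3S)-2-[3,4-bis(benzyloxy)phenyl]-5,7-bis{[3,4-bis(benzyloxy)benzyl]oxy}-3-{(2R)-2-[4-(benzyloxy)phenyl]-4-oxo-5,7-bis(triisopropylsilyloxy)chroman-8-yl}chroman-4-one
Product: 20 (2R,3S)-2-[3,4-bis(benzyloxy)phenyl]-5,7-bis{[3,4-bis(benzyloxy)benzyl]oxy}-3-{(2R)-2-[4-(benzyloxy)phenyl]-5,7-dihydroxy-4-oxochroman-8-yl}chroman-4-one
Conditions: n-Bu4NF, AcOH (1:1.2), THF, 0 °C
Reagents that add atoms: none
Why: Fluoride cleaves the aryl silyl ethers, which are now activated as vinylogous silyl esters; acetic acid keeps the phenols protonated so that neither flavanone should open by retro-oxa-Michael reaction.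

Step 16
Reactants: 20 (2R,3S)-2-[3,4-bis(benzyloxy)phenyl]-5,7-bis{[3,4-bis(benzyloxy)benzyl]oxy}-3-{(2R)-2-[4-(benzyloxy)phenyl]-5,7-dihydroxy-4-oxochroman-8-yl}chroman-4-one
Product: 21 (2R,3S)-2-(3,4-dihydroxyphenyl)-5,7-dihydroxy-3-[(2R)-5,7-dihydroxy-2-(4-hydroxyphenyl)-4-oxochroman-8-yl]chroman-4-one
Conditions: H2 (1 atm), Pd/C (10%), EtOAc–MeOH, rt
Reagents that add atoms: none
Why: Catalytic hydrogenolysis of all nine benzylic C–O bonds (three aryl benzyl ethers and two aryl dialkoxybenzyl ethers, each with two benzyl ethers of its own) under neutral conditions; flavanone carbonyls and C2–O1 bonds normally survive short exposure at atmospheric pressure.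

## Compound list

1 | 2',4',6'-trihydroxyacetophenone | CC(=O)c1c(O)cc(O)cc1O | starting material
2 | 1-[2-hydroxy-4,6-bis(triisopropylsilyloxy)phenyl]ethanone | CC(=O)c1c(O)cc(O[Si](C(C)C)(C(C)C)C(C)C)cc1O[Si](C(C)C)(C(C)C)C(C)C | intermediate
3 | 1-[3-bromo-2-hydroxy-4,6-bis(triisopropylsilyloxy)phenyl]ethanone | CC(=O)c1c(O)c(Br)c(O[Si](C(C)C)(C(C)C)C(C)C)cc1O[Si](C(C)C)(C(C)C)C(C)C | intermediate
4 | (E)-1-[3-bromo-2-hydroxy-4,6-bis(triisopropylsilyloxy)phenyl]-3-(dimethylamino)prop-2-en-1-one | CN(C)/C=C/C(=O)c1c(O)c(Br)c(O[Si](C(C)C)(C(C)C)C(C)C)cc1O[Si](C(C)C)(C(C)C)C(C)C | intermediate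
5 | 8-bromo-5,7-bis(triisopropylsilyloxy)-4H-chromen-4-one | O=c1ccoc2c(Br)c(O[Si](C(C)C)(C(C)C)C(C)C)cc(O[Si](C(C)C)(C(C)C)C(C)C)c12 | intermediate
6 | 4-(benzyloxy)phenylboronic acid | OB(O)c1ccc(OCc2ccccc2)cc1 | starting material
7 | (2R)-2-[4-(benzyloxy)phenyl]-8-bromo-5,7-bis(triisopropylsilyloxy)chroman-4-one | O=C1C[C@H](c2ccc(OCc3ccccc3)cc2)Oc2c(Br)c(O[Si](C(C)C)(C(C)C)C(C)C)cc(O[Si](C(C)C)(C(C)C)C(C)C)c12 | intermediate
8 | (2R,4R)-2-[4-(benzyloxy)phenyl]-8-bromo-5,7-bis(triisopropylsilyloxy)chroman-4-ol (2,4-cis) | O[C@@H]1C[C@H](c2ccc(OCc3ccccc3)cc2)Oc2c(Br)c(O[Si](C(C)C)(C(C)C)C(C)C)cc(O[Si](C(C)C)(C(C)C)C(C)C)c12 | intermediate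
9 | (2R,4R)-2-[4-(benzyloxy)phenyl]-8-bromo-4-(triethylsilyloxy)-5,7-bis(triisopropylsilyloxy)chroman | CC[Si](CC)(CC)O[C@@H]1C[C@H](c2ccc(OCc3ccccc3)cc2)Oc2c(Br)c(O[Si](C(C)C)(C(C)C)C(C)C)cc(O[Si](C(C)C)(C(C)C)C(C)C)c12 | intermediate
10 | 3,4-bis(benzyloxy)benzyl chloride | ClCc1ccc(OCc2ccccc2)c(OCc2ccccc2)c1 | starting material
11 | 1-(4-{[3,4-bis(benzyloxy)benzyl]oxy}-2,6-dihydroxyphenyl)ethanone | CC(=O)c1c(O)cc(OCc2ccc(OCc3ccccc3)c(OCc3ccccc3)c2)cc1O | intermediate
12 | 1-(2,4-bis{[3,4-bis(benzyloxy)benzyl]oxy}-6-hydroxyphenyl)ethanone | CC(=O)c1c(O)cc(OCc2ccc(OCc3ccccc3)c(OCc3ccccc3)c2)cc1OCc1ccc(OCc2ccccc2)c(OCc2ccccc2)c1 | intermediate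
13 | 1-(2,4,6-tris{[3,4-bis(benzyloxy)benzyl]oxy}phenyl)ethanone | CC(=O)c1c(OCc2ccc(OCc3ccccc3)c(OCc3ccccc3)c2)cc(OCc2ccc(OCc3ccccc3)c(OCc3ccccc3)c2)cc1OCc1ccc(OCc2ccccc2)c(OCc2ccccc2)c1 | intermediate
14 | 2-{(2R,4R)-2-[4-(benzyloxy)phenyl]-4-(triethylsilyloxy)-5,7-bis(triisopropylsilyloxy)chroman-8-yl}-1-(2,4,6-tris{[3,4-bis(benzyloxy)benzyl]oxy}phenyl)ethanone | CC[Si](CC)(CC)O[C@@H]1C[C@H](c2ccc(OCc3ccccc3)cc2)Oc2c(CC(=O)c3c(OCc4ccc(OCc5ccccc5)c(OCc5ccccc5)c4)cc(OCc4ccc(OCc5ccccc5)c(OCc5ccccc5)c4)cc3OCc3ccc(OCc4ccccc4)c(OCc4ccccc4)c3)c(O[Si](C(C)C)(C(C)C)C(C)C)cc(O[Si](C(C)C)(C(C)C)C(C)C)c12 | intermediate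
15 | 2-diazo-2-{(2R,4R)-2-[4-(benzyloxy)phenyl]-4-(triethylsilyloxy)-5,7-bis(triisopropylsilyloxy)chroman-8-yl}-1-(2,4,6-tris{[3,4-bis(benzyloxy)benzyl]oxy}phenyl)ethanone | CC[Si](CC)(CC)O[C@@H]1C[C@H](c2ccc(OCc3ccccc3)cc2)Oc2c(C(=[N+]=[N-])C(=O)c3c(OCc4ccc(OCc5ccccc5)c(OCc5ccccc5)c4)cc(OCc4ccc(OCc5ccccc5)c(OCc5ccccc5)c4)cc3OCc3ccc(OCc4ccccc4)c(OCc4ccccc4)c3)c(O[Si](C(C)C)(C(C)C)C(C)C)cc(O[Si](C(C)C)(C(C)C)C(C)C)c12 | intermediate
16 | (2R,3R)-2-[3,4-bis(benzyloxy)phenyl]-5,7-bis{[3,4-bis(benzyloxy)benzyl]oxy}-3-{(2R,4R)-2-[4-(benzyloxy)phenyl]-4-(triethylsilyloxy)-5,7-bis(triisopropylsilyloxy)chroman-8-yl}chroman-4-one (2,3-cis) | CC[Si](CC)(CC)O[C@@H]1C[C@H](c2ccc(OCc3ccccc3)cc2)Oc2c([C@H]3C(=O)c4c(OCc5ccc(OCc6ccccc6)c(OCc6ccccc6)c5)cc(OCc5ccc(OCc6ccccc6)c(OCc6ccccc6)c5)cc4O[C@H]3c3ccc(OCc4ccccc4)c(OCc4ccccc4)c3)c(O[Si](C(C)C)(C(C)C)C(C)C)cc(O[Si](C(C)C)(C(C)C)C(C)C)c12 | intermediate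
17 | (2R,3S)-2-[3,4-bis(benzyloxy)phenyl]-5,7-bis{[3,4-bis(benzyloxy)benzyl]oxy}-3-{(2R,4R)-2-[4-(benzyloxy)phenyl]-4-(triethylsilyloxy)-5,7-bis(triisopropylsilyloxy)chroman-8-yl}chroman-4-one (2,3-trans) | CC[Si](CC)(CC)O[C@@H]1C[C@H](c2ccc(OCc3ccccc3)cc2)Oc2c([C@@H]3C(=O)c4c(OCc5ccc(OCc6ccccc6)c(OCc6ccccc6)c5)cc(OCc5ccc(OCc6ccccc6)c(OCc6ccccc6)c5)cc4O[C@H]3c3ccc(OCc4ccccc4)c(OCc4ccccc4)c3)c(O[Si](C(C)C)(C(C)C)C(C)C)cc(O[Si](C(C)C)(C(C)C)C(C)C)c12 | intermediate
18 | (2R,3S)-2-[3,4-bis(benzyloxy)phenyl]-5,7-bis{[3,4-bis(benzyloxy)benzyl]oxy}-3-{(2R,4R)-2-[4-(benzyloxy)phenyl]-4-hydroxy-5,7-bis(triisopropylsilyloxy)chroman-8-yl}chroman-4-one | O[C@@H]1C[C@H](c2ccc(OCc3ccccc3)cc2)Oc2c([C@@H]3C(=O)c4c(OCc5ccc(OCc6ccccc6)c(OCc6ccccc6)c5)cc(OCc5ccc(OCc6ccccc6)c(OCc6ccccc6)c5)cc4O[C@H]3c3ccc(OCc4ccccc4)c(OCc4ccccc4)c3)c(O[Si](C(C)C)(C(C)C)C(C)C)cc(O[Si](C(C)C)(C(C)C)C(C)C)c12 | intermediate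
19 | (2R,3S)-2-[3,4-bis(benzyloxy)phenyl]-5,7-bis{[3,4-bis(benzyloxy)benzyl]oxy}-3-{(2R)-2-[4-(benzyloxy)phenyl]-4-oxo-5,7-bis(triisopropylsilyloxy)chroman-8-yl}chroman-4-one | O=C1C[C@H](c2ccc(OCc3ccccc3)cc2)Oc2c([C@@H]3C(=O)c4c(OCc5ccc(OCc6ccccc6)c(OCc6ccccc6)c5)cc(OCc5ccc(OCc6ccccc6)c(OCc6ccccc6)c5)cc4O[C@H]3c3ccc(OCc4ccccc4)c(OCc4ccccc4)c3)c(O[Si](C(C)C)(C(C)C)C(C)C)cc(O[Si](C(C)C)(C(C)C)C(C)C)c12 | intermediate
20 | (2R,3S)-2-[3,4-bis(benzyloxy)phenyl]-5,7-bis{[3,4-bis(benzyloxy)benzyl]oxy}-3-{(2R)-2-[4-(benzyloxy)phenyl]-5,7-dihydroxy-4-oxochroman-8-yl}chroman-4-one | O=C1C[C@H](c2ccc(OCc3ccccc3)cc2)Oc2c([C@@H]3C(=O)c4c(OCc5ccc(OCc6ccccc6)c(OCc6ccccc6)c5)cc(OCc5ccc(OCc6ccccc6)c(OCc6ccccc6)c5)cc4O[C@H]3c3ccc(OCc4ccccc4)c(OCc4ccccc4)c3)c(O)cc(O)c12 | intermediate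
21 | (2R,3S)-2-(3,4-dihydroxyphenyl)-5,7-dihydroxy-3-[(2R)-5,7-dihydroxy-2-(4-hydroxyphenyl)-4-oxochroman-8-yl]chroman-4-one (CNP0105436.3) | O=C1C[C@H](c2ccc(O)cc2)Oc2c1c(O)cc(O)c2[C@@H]1C(=O)c2c(O)cc(O)cc2O[C@H]1c1ccc(O)c(O)c1 | target

## Step count and risks

Total step count: 16. Longest linear sequence: 13 steps (steps 1–6 and 10–16 from 1); steps 7–9 form a three-step side branch from 1.

**Step 12 (key step).**
- What may go wrong: the ether oxygen attacks the carbene and a [1,2]-benzyl shift follows, giving a benzofuranone skeleton instead of ring C. The electron-rich migrating group makes this shift easy. The choice between the two benzylic hydrogens may also be poor if the chiral lower unit works against the catalyst. During the base-mediated C3 equilibration, retro-oxa-Michael opening of ring C could erode the C2 configuration.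
- Fallback (from 14, back at 17): one ortho dialkoxybenzyl ether is removed by chelation-assisted cleavage with MgBr2·OEt2 to give the 2'-hydroxy deoxybenzoin F1. Piperidine-mediated condensation with 3,4-bis(benzyloxy)benzaldehyde (aldol condensation, then oxa-Michael closure) closes ring C from the oxygen side. Without facial control it should give 17 together with its (2S,3R) diastereomer F2. The two are diastereomers because the lower unit is enantiopure, and are separated by chromatography. The masked lower unit has no base-sensitive group.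

**Step 10.**
- What may go wrong: oxidative addition and transmetalation at the doubly ortho-substituted bromide are slow. Protodebromination and base-induced loss of the O7'' silyl group can then take over on prolonged heating.
- Fallback (from 9, back at 14): Stille coupling of 9 with allyltributyltin [Pd(PPh3)4, toluene, 110 °C] should give the 8-allyl flavan F3. OsO4/NaIO4 cleavage gives the arylacetaldehyde F4. Separately, phloroglucinol is etherified three times with 10 to the triether F5 and monobrominated with NBS to the aryl bromide F6. Bromine–lithium exchange (n-BuLi, −78 °C), transmetalation with CeCl3 and addition to F4 gives the carbinol F7. Dess–Martin oxidation converts F7 into 14.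

**Step 4.**
- What may go wrong: carbopalladation is sluggish on an electron-rich chromone with a bulky peri silyloxy group, so protodeboronation of 6 competes. Facial selectivity may also be insufficient.
- Fallback (from 5, back at 8): the addition is run with the achiral ligand 2,2'-bipyridine to give the racemic flavanone F8. This is resolved by asymmetric transfer hydrogenation [RuCl(p-cymene)[(R,R)-TsDPEN] or its antipode, HCO2H–Et3N]. The 2R enantiomer is reduced to 8 and the unreacted 2S flavanone F9 is separated. Half the material is lost, but step 5 is absorbed.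

**Step 3.**
- What may go wrong: methoxide released from the formamide acetal cleaves the aryl silyl ethers, which are activated by the para/ortho acyl group, and the freed phenols are methylated.
- Fallback (from 1, back at 5): the chromone is made before protection. 1 is converted with triethyl orthoformate and HClO4, then hot water, into 5,7-dihydroxy-4H-chromen-4-one F10. Silylation (i-Pr3SiOTf, 2,6-lutidine) gives 5,7-bis(triisopropylsilyloxy)-4H-chromen-4-one F11. NBS bromination at C8, the position not flanked by two silyloxy groups, gives 5.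

**Step 16.**
- What may go wrong: nine hydrogenolyses on a poorly soluble polyphenol may stall. Prolonged exposure risks reductive opening of the benzylic C2–O1 bonds or reduction of the carbonyl groups.
- Fallback (from 20, directly to 21): non-reductive debenzylation with BCl3 and pentamethylbenzene as cation scavenger in CH2Cl2 at −78 °C. No new intermediate is involved.

## Further compounds

F1 | step 12 | 2-{(2R,4R)-2-[4-(benzyloxy)phenyl]-4-(triethylsilyloxy)-5,7-bis(triisopropylsilyloxy)chroman-8-yl}-1-(2-hydroxy-4,6-bis{[3,4-bis(benzyloxy)benzyl]oxy}phenyl)ethanone | CC[Si](CC)(CC)O[C@@H]1C[C@H](c2ccc(OCc3ccccc3)cc2)Oc2c(CC(=O)c3c(O)cc(OCc4ccc(OCc5ccccc5)c(OCc5ccccc5)c4)cc3OCc3ccc(OCc4ccccc4)c(OCc4ccccc4)c3)c(O[Si](C(C)C)(C(C)C)C(C)C)cc(O[Si](C(C)C)(C(C)C)C(C)C)c12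
F2 | step 12 | (2S,3R)-2-[3,4-bis(benzyloxy)phenyl]-5,7-bis{[3,4-bis(benzyloxy)benzyl]oxy}-3-{(2R,4R)-2-[4-(benzyloxy)phenyl]-4-(triethylsilyloxy)-5,7-bis(triisopropylsilyloxy)chroman-8-yl}chroman-4-one | CC[Si](CC)(CC)O[C@@H]1C[C@H](c2ccc(OCc3ccccc3)cc2)Oc2c([C@H]3C(=O)c4c(OCc5ccc(OCc6ccccc6)c(OCc6ccccc6)c5)cc(OCc5ccc(OCc6ccccc6)c(OCc6ccccc6)c5)cc4O[C@@H]3c3ccc(OCc4ccccc4)c(OCc4ccccc4)c3)c(O[Si](C(C)C)(C(C)C)C(C)C)cc(O[Si](C(C)C)(C(C)C)C(C)C)c12
F3 | step 10 | (2R,4R)-8-allyl-2-[4-(benzyloxy)phenyl]-4-(triethylsilyloxy)-5,7-bis(triisopropylsilyloxy)chroman | CC[Si](CC)(CC)O[C@@H]1C[C@H](c2ccc(OCc3ccccc3)cc2)Oc2c(CC=C)c(O[Si](C(C)C)(C(C)C)C(C)C)cc(O[Si](C(C)C)(C(C)C)C(C)C)c12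
F4 | step 10 | 2-{(2R,4R)-2-[4-(benzyloxy)phenyl]-4-(triethylsilyloxy)-5,7-bis(triisopropylsilyloxy)chroman-8-yl}acetaldehyde | CC[Si](CC)(CC)O[C@@H]1C[C@H](c2ccc(OCc3ccccc3)cc2)Oc2c(CC=O)c(O[Si](C(C)C)(C(C)C)C(C)C)cc(O[Si](C(C)C)(C(C)C)C(C)C)c12
F5 | step 10 | 1,3,5-tris{[3,4-bis(benzyloxy)benzyl]oxy}benzene | c1c(OCc2ccc(OCc3ccccc3)c(OCc3ccccc3)c2)cc(OCc2ccc(OCc3ccccc3)c(OCc3ccccc3)c2)cc1OCc1ccc(OCc2ccccc2)c(OCc2ccccc2)c1
F6 | step 10 | 2-bromo-1,3,5-tris{[3,4-bis(benzyloxy)benzyl]oxy}benzene | Brc1c(OCc2ccc(OCc3ccccc3)c(OCc3ccccc3)c2)cc(OCc2ccc(OCc3ccccc3)c(OCc3ccccc3)c2)cc1OCc1ccc(OCc2ccccc2)c(OCc2ccccc2)c1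
F7 | step 10 | 2-{(2R,4R)-2-[4-(benzyloxy)phenyl]-4-(triethylsilyloxy)-5,7-bis(triisopropylsilyloxy)chroman-8-yl}-1-(2,4,6-tris{[3,4-bis(benzyloxy)benzyl]oxy}phenyl)ethanol (mixture of carbinol epimers) | CC[Si](CC)(CC)O[C@@H]1C[C@H](c2ccc(OCc3ccccc3)cc2)Oc2c(CC(O)c3c(OCc4ccc(OCc5ccccc5)c(OCc5ccccc5)c4)cc(OCc4ccc(OCc5ccccc5)c(OCc5ccccc5)c4)cc3OCc3ccc(OCc4ccccc4)c(OCc4ccccc4)c3)c(O[Si](C(C)C)(C(C)C)C(C)C)cc(O[Si](C(C)C)(C(C)C)C(C)C)c12
F8 | step 4 | racemic 2-[4-(benzyloxy)phenyl]-8-bromo-5,7-bis(triisopropylsilyloxy)chroman-4-one | O=C1CC(c2ccc(OCc3ccccc3)cc2)Oc2c(Br)c(O[Si](C(C)C)(C(C)C)C(C)C)cc(O[Si](C(C)C)(C(C)C)C(C)C)c12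
F9 | step 4 | (2S)-2-[4-(benzyloxy)phenyl]-8-bromo-5,7-bis(triisopropylsilyloxy)chroman-4-one | O=C1C[C@@H](c2ccc(OCc3ccccc3)cc2)Oc2c(Br)c(O[Si](C(C)C)(C(C)C)C(C)C)cc(O[Si](C(C)C)(C(C)C)C(C)C)c12
F10 | step 3 | 5,7-dihydroxy-4H-chromen-4-one | O=c1ccoc2cc(O)cc(O)c12
F11 | step 3 | 5,7-bis(triisopropylsilyloxy)-4H-chromen-4-one | O=c1ccoc2cc(O[Si](C(C)C)(C(C)C)C(C)C)cc(O[Si](C(C)C)(C(C)C)C(C)C)c12
F0 | step 16 | none | none
A1 | alternative 1 | (2R,3S)-3-[4-(benzyloxy)-2-hydroxy-6-(triisopropylsilyloxy)phenyl]-2-[3,4-bis(benzyloxy)phenyl]-5,7-bis(benzyloxy)chroman | Oc1cc(OCc2ccccc2)cc(O[Si](C(C)C)(C(C)C)C(C)C)c1[C@@H]1Cc2c(OCc3ccccc3)cc(OCc3ccccc3)cc2O[C@H]1c1ccc(OCc2ccccc2)c(OCc2ccccc2)c1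
A2 | alternative 1 | {[(2R,3S)-2-[3,4-bis(benzyloxy)phenyl]-5,7-bis(benzyloxy)chroman-3-yl]ethynyloxy}triisopropylsilane | CC(C)[Si](C(C)C)(C(C)C)OC#C[C@@H]1Cc2c(OCc3ccccc3)cc(OCc3ccccc3)cc2O[C@H]1c1ccc(OCc2ccccc2)c(OCc2ccccc2)c1
A3 | alternative 1 | 3-(benzyloxy)cyclobut-2-en-1-one | O=C1C=C(OCc2ccccc2)C1
A4 | alternative 2 | (2R,3S)-2-[3,4-bis(benzyloxy)phenyl]-5,7-bis(benzyloxy)-3-[2,4,6-tris(pivaloyloxy)phenyl]chroman | CC(C)(C)C(=O)Oc1cc(OC(=O)C(C)(C)C)cc(OC(=O)C(C)(C)C)c1[C@@H]1Cc2c(OCc3ccccc3)cc(OCc3ccccc3)cc2O[C@H]1c1ccc(OCc2ccccc2)c(OCc2ccccc2)c1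
A5 | alternative 2 | 2-(hydroxymethyl)-3,5-bis(benzyloxy)phenol | OCc1c(O)cc(OCc2ccccc2)cc1OCc1ccccc1
A6 | alternative 2 | (E)-1-[3,4-bis(benzyloxy)phenyl]-2-[2,4,6-tris(pivaloyloxy)phenyl]ethene | CC(C)(C)C(=O)Oc1cc(OC(=O)C(C)(C)C)cc(OC(=O)C(C)(C)C)c1/C=C/c1ccc(OCc2ccccc2)c(OCc2ccccc2)c1
A7 | alternative 3 | (2R,3S)-2-[3,4-bis(benzyloxy)phenyl]-5,7-bis(benzyloxy)-3-[2,4,6-tris(methoxymethoxy)phenyl]chroman-4-one | COCOc1cc(OCOC)cc(OCOC)c1[C@@H]1C(=O)c2c(OCc3ccccc3)cc(OCc3ccccc3)cc2O[C@H]1c1ccc(OCc2ccccc2)c(OCc2ccccc2)c1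
A8 | alternative 3 | methyl (2S,3R)-3-[3,4-bis(benzyloxy)phenyl]-3-hydroxy-2-[2,4,6-tris(methoxymethoxy)phenyl]propanoate | COCOc1cc(OCOC)cc(OCOC)c1[C@@H]([C@@H](O)c1ccc(OCc2ccccc2)c(OCc2ccccc2)c1)C(=O)OC
A9 | alternative 3 | 3,5-bis(benzyloxy)-2-(trimethylsilyl)phenyl trifluoromethanesulfonate | C[Si](C)(C)c1c(OCc2ccccc2)cc(OCc2ccccc2)cc1OS(=O)(=O)C(F)(F)F
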